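## The problem

The target is a trans-fused hydroazulene. Ring A is the cycloheptene C1–C6 plus C10, ring B the cyclopentane C6–C10, and they share the C6–C10 bond. C1 carries the angelate, C2=C3 is the olefin (methyl on C3), C5 carries the veratrate, C7 is the C(OH)(isopropyl) carbon and C10 bears the angular methyl. Five stereocentres must be set (1R,5S,6S,7R,10S). Two of them, the all-carbon C10 and the carbinol C7, are fully substituted and flank the fusion methine C6, so C6–C10 is the most congested bond of the skeleton. C10 cannot be corrected once made. C6 can be epimerised while C5 is a ketone, the β-hydroxyl on C7 can deliver hydride to C5 from its own face, and C1 has no such helper and must be set against the neighbouring angular methyl. The angelate isomerises to the tiglate with base, nucleophilic catalysts or heat and sits on an allylic carbon that ionises easily. The tertiary β-hydroxy ketone met on the way can undergo retro-aldol cleavage or dehydration, so the esters come last. The key step is possible because ring A divides into the five-carbon run C6–C5–C4–C3–C2 (oxygen on C5, methyl on C3), which is a 2-silyloxyvinyl methylcyclopropane in disguise, and the two-carbon unit C10–C1, which is the internal double bond of a 1,1-disubstituted allene whose terminal CH2 is a latent C1 ketone. The three carbons C7–C8–C9 that join these units are the rest of ring B.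

## Retrosynthesis

**Esters.** The two acyl C–O bonds are cut first. Target 30 comes from allylic alcohol 27 and angelic acid 28, and the veratrate of 23 from diol 21 and acid chloride 22. The angelate goes on last because nothing after it may be basic, nucleophilic or hot. The veratrate goes on early because it is robust and distinguishes the secondary C5 hydroxyl from the hindered tertiary C7 hydroxyl without a protecting group.

**C1 carbinol and C2=C3 olefin.** Alcohol 27 is traced to enone 26 (C1–H bond), 26 to ketone 25 (C2–H and C3–H removed), and 25 to the exocyclic methylene compound 23 (C1=CH2 cleaved). This order is preferred because the C1 ketone is flanked by quaternary C10 and can enolise only towards C2, so the position of the olefin is unambiguous. The forward reduction must put hydride on the face of the angular methyl, which asks for reagent control.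

**C5 and C6.** Diol 21 comes from trans-fused hydroxy ketone 20 by hydride delivery from the C7 hydroxyl. Ketone 20 comes from its cis-fused C6 epimer 19 by equilibration, and 19 from bis-silyl cycloadduct 18 by cleavage of both Si–O bonds. A concerted metallacycle cannot give the trans fusion directly, so the fusion is corrected at the only stage where C6 is acidic.

**Key disconnection.** In 18 the bonds C6–C10 and C1–C2 are cut together. This opens both rings and leads to the open-chain allene–vinylcyclopropane 17. Cutting either bond alone would leave a medium ring or a quaternary centre to be made separately. The precursor is far simpler: one tertiary carbinol and one enantiopure cyclopropane. The forward reaction must deliver C10 with the right absolute sense. That is asked of the cyclopropane, whose configuration decides which face of C6 the metal occupies, so 17 must be a single (1S,2S)-cyclopropane diastereomer.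

**Tertiary carbinol.** Precursor 17 is the bis-silyl derivative of β-hydroxy ketone 16. A direct enantioselective aldol addition to a dialkyl ketone is not reliable, so the C7–O bond is cut as a formal hydration of enone 12 with the C5 carbinol as relay. Ketone 16 comes from 1,3-diol 15, 15 from epoxy alcohol 14 (C6–H), 14 from allylic alcohol 13 (C6–O and C7–O) and 13 from enone 12 (C5–H). Each forward step is a standard, allene-tolerant reaction.

**Enone.** Enone 12 is cut at C7–C8 and C5–C6 into bromide 6 (as its Grignard reagent 10), alkyne 9 and acid chloride 8. A syn carbocupration fixes the olefin geometry, which an olefination of a hindered ketone would not.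

**Fragments.** Bromide 6 comes from alcohol 5 and ester 4, and 4 from but-2-yn-1-ol 1 and orthoester 2 by a rearrangement that makes the allene. Acid chloride 8 comes from acid 7.

## Roads not taken

**Alternative 1:** The cut is the C1–C10 bond, with the C5–O bond of a cyclic allyl ether as the bond that is given up. In the forward key step, lithiation at the allylic O–CH2 carbon triggers a [2,3]-Wittig shift onto the cyclopentene carbon. This forms C1–C10 and turns the oxygen into the C1 alkoxide of cycloheptadienol A1. Its merit is real: C1 and C10 are created in one ordered transition state, so the trans relation of the C1 oxygen and the angular methyl is built in. That is the one relation the chosen plan must set by reagent control, and there this road is better. Its weak points are these: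
- C5 loses its oxygen and C6 its hydrogen, so two stereocentres must be rebuilt on a C5=C6 olefin.
- The ether methine next to the cyclopentene is also acidic, so the site of lithiation is in doubt, and a [1,2] shift competes.
- The shift must form a quaternary centre.
- The isopropyl carbinol still has to be added to the C7 ketone.

The chosen plan sets against this that both rings, C5 oxygen and C7 carbinol are in place after one step.

**Alternative 2:** The cut is the C6–C10 bond alone. In the forward key step Rh2(OAc)4 generates a carbenoid that inserts into a tertiary C–H bond with retention and closes ring B as cyclopentanone A2. Its merit is security: the absolute configuration of C10 comes from a simple methyl-bearing stereocentre by a well-understood insertion, with no question of matched and mismatched elements. In this respect it is better than the relay used here. Its weakness is reach: one ring, one bond and one stereocentre are made. The seven-membered ring with its four substituents, the C7 carbinol and an epimerisable β-keto ester centre remain, so the route would be much longer. The chosen plan accepts more risk in one step for far greater convergence.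

**Alternative 3:** The cut removes C2 from ring A, so that the target derives from a trans-hydrindanone. In the forward key step the silyl enol ether is cyclopropanated (Et2Zn, CH2I2), opened with FeCl3 and dehydrochlorinated to enone A3. Its merits are these:
- The trans fusion and the C5 and C7 centres are set in a six–five system, where control is best understood.
- No epimerisation is needed.
- A3 is the O-silyl counterpart of enone 26, so the end game would be shared; for the late stage it is as good as the chosen plan.

Its weak points are these: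
- The hydrindanone with four stereocentres is itself a long synthesis.
- FeCl3 is an oxidant and Lewis acid that the electron-rich veratrate and a tertiary trimethylsilyl ether may not survive.
- The C1 reduction problem is left unchanged.

The chosen plan reaches the bicyclic core in fewer operations.

Key step: step 11

Assumptions: locants C1–C10 are those defined above and are kept for open-chain intermediates; α is the face of the C6 hydrogen in 30, β that of the C10 methyl. Acid 7 is taken to be bought as the single (1S,2S) enantiomer (it is also the known product of (R)-propylene oxide and triethyl phosphonoacetate).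

## Route

Step 1
Reactants: 1 but-2-yn-1-ol; 2 triethyl orthoacetate
Product: 4 ethyl 3-methylpenta-3,4-dienoate, via ketene acetal 3 (not isolated)
Conditions: EtCO2H (cat.), neat, 140 °C, EtOH distilled off
Reagents that add atoms: none
Why: Johnson–Claisen rearrangement: acid-catalysed exchange gives the propargyl ketene acetal 3, whose [3,3] shift onto the alkyne creates the 1,1-disubstituted allene that carries the future C10 methyl, C1 and the exocyclic CH2.

Step 2
Reactants: 4 ethyl 3-methylpenta-3,4-dienoate
Product: 5 3-methylpenta-3,4-dien-1-ol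
Conditions: LiAlH4, Et2O, 0 °C
Reagents that add atoms: none
Why: Ester reduction with LiAlH4; an isolated allene is not attacked by nucleophilic hydride, and the low temperature avoids base-induced isomerisation to the conjugated diene.

Step 3
Reactants: 5 3-methylpenta-3,4-dien-1-ol
Product: 6 5-bromo-3-methylpenta-1,2-diene
Conditions: CBr4, PPh3, CH2Cl2, 0 °C
Reagents that add atoms: carbon tetrabromide, BrC(Br)(Br)Br
Why: Appel reaction: bromide displaces the alkoxyphosphonium group at a primary, non-allylic carbon under neutral conditions, so the allene is not disturbed.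

Step 4
Reactants: 7 (1S,2S)-2-methylcyclopropane-1-carboxylic acid
Product: 8 (1S,2S)-2-methylcyclopropane-1-carbonyl chloride
Conditions: (COCl)2, DMF (cat.), CH2Cl2, 0 °C → rt; used crude
Reagents that add atoms: oxalyl chloride, O=C(Cl)C(Cl)=O
Why: Acid chloride formation through the chloroiminium salt from DMF; no base is present and the cyclopropane α-hydrogen does not enolise, so both stereocentres are kept.

Step 5
Reactants: 6 5-bromo-3-methylpenta-1,2-diene; 9 3-methylbut-1-yne; 8 (1S,2S)-2-methylcyclopropane-1-carbonyl chloride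
Product: 12 (2E)-6-methyl-1-[(1S,2S)-2-methylcyclopropyl]-3-(propan-2-yl)octa-2,6,7-trien-1-one, via Grignard reagent 10 (not isolated), via alkenylcopper 11 (not isolated)
Conditions: Mg, Et2O; CuBr·SMe2, Et2O/Me2S, −45 °C; 9, −25 °C; 8, Pd(PPh3)4 (3 mol %), THF, −25 → 0 °C
Reagents that add atoms: none
Why: Normant carbocupration: the alkylcopper from 10 adds syn across the terminal alkyne with the alkyl group on the substituted carbon, giving 11 of fixed geometry; acylation under zerovalent palladium catalysis goes with retention, so the chain is cis and the isopropyl group trans to the carbonyl.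

Step 6
Reactants: 12 (2E)-6-methyl-1-[(1S,2S)-2-methylcyclopropyl]-3-(propan-2-yl)octa-2,6,7-trien-1-one
Product: 13 (1S,2E)-6-methyl-1-[(1S,2S)-2-methylcyclopropyl]-3-(propan-2-yl)octa-2,6,7-trien-1-ol
Conditions: (R)-2-methyl-CBS-oxazaborolidine (20 mol %), catecholborane, toluene, −78 °C
Reagents that add atoms: none
Why: Corey–Bakshi–Shibata reduction: the oxazaborolidine binds the carbonyl anti to the larger, β,β-disubstituted alkenyl group and delivers hydride 1,2, which with the (R)-catalyst should give the (S) carbinol at C5; catecholborane at −78 °C leaves the allene alone.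

Step 7
Reactants: 13 (1S,2E)-6-methyl-1-[(1S,2S)-2-methylcyclopropyl]-3-(propan-2-yl)octa-2,6,7-trien-1-ol
Product: 14 (S)-[(1S,2S)-2-methylcyclopropyl][(2R,3R)-3-(3-methylpenta-3,4-dien-1-yl)-3-(propan-2-yl)oxiran-2-yl]methanol
Conditions: VO(acac)2 (cat.), t-BuOOH, CH2Cl2, 0 °C
Reagents that add atoms: tert-butyl hydroperoxide, CC(C)(C)OO
Why: Vanadium-catalysed hydroxyl-directed epoxidation: 1,3-allylic strain with the chain cis on C7 holds the carbinol hydrogen in the olefin plane, so the vanadate ester delivers oxygen to one face and the threo epoxy alcohol results, which sets C7; the allene has no directing hydroxyl and is not touched.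

Step 8
Reactants: 14 (S)-[(1S,2S)-2-methylcyclopropyl][(2R,3R)-3-(3-methylpenta-3,4-dien-1-yl)-3-(propan-2-yl)oxiran-2-yl]methanol
Product: 15 (1R,3S)-6-methyl-1-[(1S,2S)-2-methylcyclopropyl]-3-(propan-2-yl)octa-6,7-diene-1,3-diol
Conditions: NaAlH2(OCH2CH2OMe)2 (Red-Al), THF, 0 °C
Reagents that add atoms: none
Why: Regioselective Red-Al opening of a 2,3-epoxy alcohol: the aluminate bound to the C5 oxygen delivers hydride intramolecularly to C6, the C7–O bond is not touched, and the 1,3-diol keeps the C7 configuration.

Step 9
Reactants: 15 (1R,3S)-6-methyl-1-[(1S,2S)-2-methylcyclopropyl]-3-(propan-2-yl)octa-6,7-diene-1,3-diol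
Product: 16 (3S)-3-hydroxy-6-methyl-1-[(1S,2S)-2-methylcyclopropyl]-3-(propan-2-yl)octa-6,7-dien-1-one
Conditions: Dess–Martin periodinane, NaHCO3, CH2Cl2, 0 °C → rt
Reagents that add atoms: none
Why: Dess–Martin oxidation of the secondary cyclopropyl carbinol; the tertiary alcohol cannot be oxidised and the bicarbonate buffer guards the β-hydroxy ketone against dehydration.

Step 10
Reactants: 16 (3S)-3-hydroxy-6-methyl-1-[(1S,2S)-2-methylcyclopropyl]-3-(propan-2-yl)octa-6,7-dien-1-one
Product: 17 (1Z,3R)-6-methyl-1-[(1S,2S)-2-methylcyclopropyl]-3-(propan-2-yl)-1,3-bis[(triethylsilyl)oxy]octa-1,6,7-triene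
Conditions: Et3SiOTf (2.5 equiv), Et3N, CH2Cl2, −78 → 0 °C
Reagents that add atoms: triethylsilyl trifluoromethanesulfonate, CC[Si](CC)(CC)OS(=O)(=O)C(F)(F)F
Why: Silyl triflate and amine silylate the tertiary alcohol and enolise the ketone (soft enolisation); only C6 can lose a proton because an enol towards the ring would be an alkylidenecyclopropane, and 1,3-allylic strain places the quaternary C7 trans to the cyclopropyl group, giving the (Z)-enol ether.

Step 11
Reactants: 17 (1Z,3R)-6-methyl-1-[(1S,2S)-2-methylcyclopropyl]-3-(propan-2-yl)-1,3-bis[(triethylsilyl)oxy]octa-1,6,7-triene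
Product: 18 (1R,3aS,6S,8aR)-3a,6-dimethyl-4-methylidene-1-(propan-2-yl)-1,8-bis[(triethylsilyl)oxy]-1,2,3,3a,4,5,6,8a-octahydroazulene (cis-fused; 3S,6R,7R,10S in the locants used here)
Conditions: [Rh(CO)2Cl]2 (5 mol %), toluene (0.01 M), 90 °C
Reagents that add atoms: none
Why: Monovalent rhodium binds the enol ether and inserts into the less substituted cyclopropane bond C4–C2, giving a rhodacyclohexene with a 2-silyloxyallyl unit C6–C5–C4; this cleavage is possible only on the face where C2 stands above the enol ether plane while C3 lies s-cis, so the (1S,2S)-cyclopropane fixes the face of C6 held by the metal. The proximal allene bond C10=C1 then inserts into the Rh–C6 bond with retention, which forms C6–C10 and closes ring B in a five-exo sense through the three-atom tether, and reductive elimination joins C1 to C2, contracting the eight-membered rhodacycle to the seven-membered ring A. The closest known reaction type is the [Rh(CO)2Cl]2-catalysed intramolecular (5+2) cycloaddition of tethered allene–vinylcyclopropanes, including 1,1-disubstituted allenes that give angular methyl groups. C6 is controlled by the cyclopropane through this stereospecific relay, and C10 is set relative to C6 by the cis fusion that the metallacycle enforces. The (R) centre at C7 is accommodated with its triethylsilyloxy group eclipsing C6–H, away from the enol silyl ether, and its isopropyl group on the face remote from rhodium. The step needs the internal allene bond to react, which the tether length and this chloro dicarbonyl catalyst favour; it needs C4–C2 and not C4–C3 cleavage, the usual course for trans-alkyl cyclopropanes with this catalyst; and it needs the (Z)-enol ether, which puts the tether syn on the allyl unit.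

Step 12
Reactants: 18 (1R,3aS,6S,8aR)-3a,6-dimethyl-4-methylidene-1-(propan-2-yl)-1,8-bis[(triethylsilyl)oxy]-1,2,3,3a,4,5,6,8a-octahydroazulene
Product: 19 (3R,3aS,6S,8aS)-3-hydroxy-6,8a-dimethyl-8-methylidene-3-(propan-2-yl)octahydroazulen-4(1H)-one (cis-fused)
Conditions: HF·pyridine, pyridine, THF, 0 °C → rt
Reagents that add atoms: none
Why: Fluoride-assisted cleavage of both Si–O bonds; the enol ether is protonated at C4, so C6 keeps the cis configuration from step 11, and the buffered medium is too mild for retro-aldol cleavage or dehydration.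

Step 13
Reactants: 19 (3R,3aS,6S,8aS)-3-hydroxy-6,8a-dimethyl-8-methylidene-3-(propan-2-yl)octahydroazulen-4(1H)-one
Product: 20 (3R,3aR,6S,8aS)-3-hydroxy-6,8a-dimethyl-8-methylidene-3-(propan-2-yl)octahydroazulen-4(1H)-one (trans-fused)
Conditions: DBU (0.3 equiv), toluene, 40 °C
Reagents that add atoms: none
Why: Base-catalysed epimerisation through the C5–C6 enolate: the trans-fused isomer should be favoured because the C5 carbonyl moves from the side of the isopropyl group to the side of the small hydroxyl, to which it can hydrogen-bond; an amidine base in a non-polar solvent keeps the alkoxide concentration, and with it retro-aldol cleavage, low.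

Step 14
Reactants: 20 (3R,3aR,6S,8aS)-3-hydroxy-6,8a-dimethyl-8-methylidene-3-(propan-2-yl)octahydroazulen-4(1H)-one
Product: 21 (3R,3aS,4S,6S,8aS)-6,8a-dimethyl-8-methylidene-3-(propan-2-yl)decahydroazulene-3,4-diol
Conditions: Me4NBH(OAc)3, MeCN/AcOH (1:1), −25 °C
Reagents that add atoms: none
Why: Evans–Saksena reduction: the triacetoxyborohydride exchanges an acetate for the C7 hydroxyl and delivers hydride within the complex to the β face of C5, giving the anti 1,3-diol with the α (S) hydroxyl; the alkene is not reduced by this reagent.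

Step 15
Reactants: 21 (3R,3aS,4S,6S,8aS)-6,8a-dimethyl-8-methylidene-3-(propan-2-yl)decahydroazulene-3,4-diol; 22 3,4-dimethoxybenzoyl chloride
Product: 23 (3R,3aS,4S,6S,8aS)-3-hydroxy-6,8a-dimethyl-8-methylidene-3-(propan-2-yl)decahydroazulen-4-yl 3,4-dimethoxybenzoate
Conditions: DMAP, Et3N, CH2Cl2, 0 °C → rt
Reagents that add atoms: none
Why: DMAP-catalysed acylation; the secondary C5 hydroxyl reacts while the tertiary C7 hydroxyl, flanked by the isopropyl group and the ring fusion, does not.

Step 16
Reactants: 23 (3R,3aS,4S,6S,8aS)-3-hydroxy-6,8a-dimethyl-8-methylidene-3-(propan-2-yl)decahydroazulen-4-yl 3,4-dimethoxybenzoate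
Product: 25 (3R,3aS,4S,6R,8aS)-3-hydroxy-6,8a-dimethyl-8-oxo-3-(propan-2-yl)decahydroazulen-4-yl 3,4-dimethoxybenzoate, via ozonide 24 (not isolated)
Conditions: O3, CH2Cl2, −78 °C, indicator dye; then PPh3, −78 °C → rt
Reagents that add atoms: ozone, [O-][O+]=O
Why: Ozonolysis of the 1,1-disubstituted exocyclic alkene and reductive work-up of ozonide 24; the alkene reacts far faster than the acyl-deactivated dimethoxyarene, and the dye marks the end point.

Step 17
Reactants: 25 (3R,3aS,4S,6R,8aS)-3-hydroxy-6,8a-dimethyl-8-oxo-3-(propan-2-yl)decahydroazulen-4-yl 3,4-dimethoxybenzoate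
Product: 26 (3R,3aS,4S,8aS)-3-hydroxy-6,8a-dimethyl-8-oxo-3-(propan-2-yl)-1,2,3,3a,4,5,8,8a-octahydroazulen-4-yl 3,4-dimethoxybenzoate
Conditions: IBX, DMSO/fluorobenzene, 65 °C
Reagents that add atoms: none
Why: IBX dehydrogenation of a ketone to the enone (enolisation, single-electron oxidation, loss of the β-hydrogen); C10 is quaternary, so only the C2–C3 position can be desaturated, and the no longer needed C3 stereocentre disappears.

Step 18
Reactants: 26 (3R,3aS,4S,8aS)-3-hydroxy-6,8a-dimethyl-8-oxo-3-(propan-2-yl)-1,2,3,3a,4,5,8,8a-octahydroazulen-4-yl 3,4-dimethoxybenzoate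
Product: 27 (3R,3aS,4S,8R,8aS)-3,8-dihydroxy-6,8a-dimethyl-3-(propan-2-yl)-1,2,3,3a,4,5,8,8a-octahydroazulen-4-yl 3,4-dimethoxybenzoate
Conditions: (S)-2-methyl-CBS-oxazaborolidine (0.5 equiv), catecholborane, toluene/CH2Cl2, −78 → −40 °C
Reagents that add atoms: none
Why: Corey–Bakshi–Shibata reduction under reagent control: with quaternary C10 as the large and vinylic C2 as the small group the (S)-catalyst should deliver hydride to the β face and give the (1R) α-alcohol, against the substrate's preference for attack anti to the angular methyl; the fully substituted β-carbon excludes 1,4-reduction.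

Step 19
Reactants: 27 (3R,3aS,4S,8R,8aS)-3,8-dihydroxy-6,8a-dimethyl-3-(propan-2-yl)-1,2,3,3a,4,5,8,8a-octahydroazulen-4-yl 3,4-dimethoxybenzoate; 28 (2Z)-2-methylbut-2-enoic acid (angelic acid)
Product: 30 (3R,3aS,4S,8R,8aS)-3-hydroxy-6,8a-dimethyl-8-{[(2Z)-2-methylbut-2-enoyl]oxy}-3-(propan-2-yl)-1,2,3,3a,4,5,8,8a-octahydroazulen-4-yl 3,4-dimethoxybenzoate, via mixed anhydride 29 (not isolated)
Conditions: 2,4,6-Cl3C6H2COCl, Et3N, toluene, rt; then 27, 75 °C
Reagents that add atoms: none
Why: Yamaguchi-type esterification through mixed anhydride 29 without a nucleophilic catalyst, conditions under which angeloyl groups are transferred to hindered alcohols without Z to E isomerisation; the tertiary hydroxyl is too hindered to react.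

## Compound list

1 | but-2-yn-1-ol | CC#CCO | starting material
2 | triethyl orthoacetate | CC(OCC)(OCC)OCC | starting material
3 | 1-(but-2-yn-1-yloxy)-1-ethoxyethene | C=C(OCC)OCC#CC | intermediate
4 | ethyl 3-methylpenta-3,4-dienoate | C=C=C(C)CC(=O)OCC | intermediate
5 | 3-methylpenta-3,4-dien-1-ol | C=C=C(C)CCO | intermediate
6 | 5-bromo-3-methylpenta-1,2-diene | C=C=C(C)CCBr | intermediate
7 | (1S,2S)-2-methylcyclopropane-1-carboxylic acid | O=C(O)[C@H]1C[C@@H]1C | starting material
8 | (1S,2S)-2-methylcyclopropane-1-carbonyl chloride | O=C(Cl)[C@H]1C[C@@H]1C | intermediate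
9 | 3-methylbut-1-yne | CC(C)C#C | starting material
10 | (3-methylpenta-3,4-dien-1-yl)magnesium bromide | C=C=C(C)CC[Mg]Br | intermediate
11 | [(1E)-5-methyl-2-(propan-2-yl)hepta-1,5,6-trien-1-yl]copper | C=C=C(C)CC/C(C(C)C)=C\[Cu] | intermediate
12 | (2E)-6-methyl-1-[(1S,2S)-2-methylcyclopropyl]-3-(propan-2-yl)octa-2,6,7-trien-1-one | C=C=C(C)CC/C(C(C)C)=C\C(=O)[C@H]1C[C@@H]1C | intermediate
13 | (1S,2E)-6-methyl-1-[(1S,2S)-2-methylcyclopropyl]-3-(propan-2-yl)octa-2,6,7-trien-1-ol | C=C=C(C)CC/C(C(C)C)=C\[C@@H](O)[C@H]1C[C@@H]1C | intermediate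
14 | (S)-[(1S,2S)-2-methylcyclopropyl][(2R,3R)-3-(3-methylpenta-3,4-dien-1-yl)-3-(propan-2-yl)oxiran-2-yl]methanol | C=C=C(C)CC[C@]1(C(C)C)O[C@@H]1[C@@H](O)[C@H]1C[C@@H]1C | intermediate
15 | (1R,3S)-6-methyl-1-[(1S,2S)-2-methylcyclopropyl]-3-(propan-2-yl)octa-6,7-diene-1,3-diol | C=C=C(C)CC[C@@](O)(C(C)C)C[C@@H](O)[C@H]1C[C@@H]1C | intermediate
16 | (3S)-3-hydroxy-6-methyl-1-[(1S,2S)-2-methylcyclopropyl]-3-(propan-2-yl)octa-6,7-dien-1-one | C=C=C(C)CC[C@@](O)(C(C)C)CC(=O)[C@H]1C[C@@H]1C | intermediate
17 | (1Z,3R)-6-methyl-1-[(1S,2S)-2-methylcyclopropyl]-3-(propan-2-yl)-1,3-bis[(triethylsilyl)oxy]octa-1,6,7-triene | C=C=C(C)CC[C@@](O[Si](CC)(CC)CC)(C(C)C)/C=C(\O[Si](CC)(CC)CC)[C@H]1C[C@@H]1C | intermediate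
18 | (1R,3aS,6S,8aR)-3a,6-dimethyl-4-methylidene-1-(propan-2-yl)-1,8-bis[(triethylsilyl)oxy]-1,2,3,3a,4,5,6,8a-octahydroazulene | C=C1C[C@H](C)C=C(O[Si](CC)(CC)CC)[C@H]2[C@]1(C)CC[C@@]2(O[Si](CC)(CC)CC)C(C)C | intermediate
19 | (3R,3aS,6S,8aS)-3-hydroxy-6,8a-dimethyl-8-methylidene-3-(propan-2-yl)octahydroazulen-4(1H)-one | C=C1C[C@H](C)CC(=O)[C@H]2[C@]1(C)CC[C@@]2(O)C(C)C | intermediate
20 | (3R,3aR,6S,8aS)-3-hydroxy-6,8a-dimethyl-8-methylidene-3-(propan-2-yl)octahydroazulen-4(1H)-one | C=C1C[C@H](C)CC(=O)[C@@H]2[C@]1(C)CC[C@@]2(O)C(C)C | intermediate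
21 | (3R,3aS,4S,6S,8aS)-6,8a-dimethyl-8-methylidene-3-(propan-2-yl)decahydroazulene-3,4-diol | C=C1C[C@H](C)C[C@H](O)[C@@H]2[C@]1(C)CC[C@@]2(O)C(C)C | intermediate
22 | 3,4-dimethoxybenzoyl chloride | COc1ccc(cc1OC)C(Cl)=O | starting material
23 | (3R,3aS,4S,6S,8aS)-3-hydroxy-6,8a-dimethyl-8-methylidene-3-(propan-2-yl)decahydroazulen-4-yl 3,4-dimethoxybenzoate | C=C1C[C@H](C)C[C@H](OC(=O)c3ccc(OC)c(OC)c3)[C@@H]2[C@]1(C)CC[C@@]2(O)C(C)C | intermediate
24 | spiro-1,2,4-trioxolane (ozonide) at C1 of 23 | C1OOC2(O1)C[C@H](C)C[C@H](OC(=O)c3ccc(OC)c(OC)c3)[C@@H]3[C@]2(C)CC[C@@]3(O)C(C)C | intermediate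
25 | (3R,3aS,4S,6R,8aS)-3-hydroxy-6,8a-dimethyl-8-oxo-3-(propan-2-yl)decahydroazulen-4-yl 3,4-dimethoxybenzoate | O=C1C[C@H](C)C[C@H](OC(=O)c3ccc(OC)c(OC)c3)[C@@H]2[C@]1(C)CC[C@@]2(O)C(C)C | intermediate
26 | (3R,3aS,4S,8aS)-3-hydroxy-6,8a-dimethyl-8-oxo-3-(propan-2-yl)-1,2,3,3a,4,5,8,8a-octahydroazulen-4-yl 3,4-dimethoxybenzoate | O=C1C=C(C)C[C@H](OC(=O)c3ccc(OC)c(OC)c3)[C@@H]2[C@]1(C)CC[C@@]2(O)C(C)C | intermediate
27 | (3R,3aS,4S,8R,8aS)-3,8-dihydroxy-6,8a-dimethyl-3-(propan-2-yl)-1,2,3,3a,4,5,8,8a-octahydroazulen-4-yl 3,4-dimethoxybenzoate | O[C@@H]1C=C(C)C[C@H](OC(=O)c3ccc(OC)c(OC)c3)[C@@H]2[C@]1(C)CC[C@@]2(O)C(C)C | intermediate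
28 | (2Z)-2-methylbut-2-enoic acid (angelic acid) | C/C=C(/C)C(=O)O | starting material
29 | (2Z)-2-methylbut-2-enoic 2,4,6-trichlorobenzoic anhydride | C/C=C(/C)C(=O)OC(=O)c1c(Cl)cc(Cl)cc1Cl | intermediate
30 | (3R,3aS,4S,8R,8aS)-3-hydroxy-6,8a-dimethyl-8-{[(2Z)-2-methylbut-2-enoyl]oxy}-3-(propan-2-yl)-1,2,3,3a,4,5,8,8a-octahydroazulen-4-yl 3,4-dimethoxybenzoate | C/C=C(/C)C(=O)O[C@@H]1C=C(C)C[C@H](OC(=O)c2ccc(OC)c(OC)c2)[C@@H]2[C@]1(C)CC[C@@]2(O)C(C)C | target

## Step count and least certain steps

Total step count: 19. Longest linear sequence: 18 steps (1 to 30 through steps 1–3 and 5–19; step 4 is a one-step branch).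

**Step 11 (key step).** The most likely failure is a slow insertion at C6, which lies between the quaternary C7 and the forming quaternary C10. The rhodacycle could then leak into cleavage of the more substituted cyclopropane bond, or the allene could oligomerise. The same would happen if the face dictated by the cyclopropane suits the C7 substituents poorly. The fallback changes the substrate, not the catalyst. It sets out from 16. One equivalent of t-BuMe2SiOTf with Et3N at −78 °C should silylate only the ketone and give (1Z,3R)-1-[(tert-butyldimethylsilyl)oxy]-6-methyl-1-[(1S,2S)-2-methylcyclopropyl]-3-(propan-2-yl)octa-1,6,7-trien-3-ol F1. Its tether carries a free hydroxyl, the slimmest possible group next to C6. Cycloaddition under the conditions of step 11 would give the hydroxy enol ether (1R,3aS,6S,8aS)-8-[(tert-butyldimethylsilyl)oxy]-3a,6-dimethyl-4-methylidene-1-(propan-2-yl)-1,2,3,3a,4,5,6,8a-octahydroazulen-1-ol F2. HF·pyridine returns the route to 19.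

**Step 18.** The catalyst may fail to override the substrate's preference for hydride attack anti to the angular methyl, giving poor facial selectivity at C1. The fallback sets out from 26 and accepts the substrate's own preference. Luche reduction (NaBH4, CeCl3·7H2O, MeOH, −78 °C) should give the 1β-alcohol (3R,3aS,4S,8S,8aS)-3,8-dihydroxy-6,8a-dimethyl-3-(propan-2-yl)-1,2,3,3a,4,5,8,8a-octahydroazulen-4-yl 3,4-dimethoxybenzoate F3. A Mitsunobu reaction with 4-nitrobenzoic acid (PPh3, DIAD, toluene) inverts C1 to the α-ester (3R,3aS,4S,8R,8aS)-3-hydroxy-6,8a-dimethyl-8-[(4-nitrobenzoyl)oxy]-3-(propan-2-yl)-1,2,3,3a,4,5,8,8a-octahydroazulen-4-yl 3,4-dimethoxybenzoate F4. K2CO3 in MeOH at 0 °C cleaves the activated 4-nitrobenzoate ahead of the electron-rich veratrate and arrives at 27.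

**Step 13.** The free tertiary aldol may undergo retro-aldol cleavage or dehydration before the fusion has equilibrated. The fallback sets out from 18 and equilibrates a species that cannot fragment. K2CO3 in MeOH should cleave only the enol ether and give the cis ketone (3R,3aS,6S,8aS)-6,8a-dimethyl-8-methylidene-3-(propan-2-yl)-3-[(triethylsilyl)oxy]octahydroazulen-4(1H)-one F5. NaOMe in MeOH then equilibrates C6 to the trans ketone (3R,3aR,6S,8aS)-6,8a-dimethyl-8-methylidene-3-(propan-2-yl)-3-[(triethylsilyl)oxy]octahydroazulen-4(1H)-one F6. HF·pyridine removes the silyl ether and the route is rejoined at 20.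

**Step 5.** Carbocupration of the α-branched alkyne by a functionalised alkylcopper may be incomplete, and the direct acylation may erode the olefin geometry. The fallback sets out from 8, 9 and 6 and builds the same bonds by cross-coupling. Acyl Sonogashira coupling of 8 with 9 (PdCl2(PPh3)2, CuI, Et3N) gives the ynone 4-methyl-1-[(1S,2S)-2-methylcyclopropyl]pent-2-yn-1-one F7. NaI in AcOH adds HI anti to give (2Z)-3-iodo-4-methyl-1-[(1S,2S)-2-methylcyclopropyl]pent-2-en-1-one F8. Negishi coupling (Pd(PPh3)4, THF) with (3-methylpenta-3,4-dien-1-yl)zinc bromide F9, made from 6 and zinc dust, replaces iodine with retention and returns to 12.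

**Step 19.** The angelate may isomerise to the tiglate at 75 °C, or the neopentyl allylic alcohol may acylate too slowly. The fallback sets out from 27 and builds the (Z)-olefin on the molecule. Esterification with 2-[bis(2,2,2-trifluoroethoxy)phosphoryl]propanoic acid (DCC, DMAP) gives (3R,3aS,4S,8R,8aS)-8-({2-[bis(2,2,2-trifluoroethoxy)phosphoryl]propanoyl}oxy)-3-hydroxy-6,8a-dimethyl-3-(propan-2-yl)-1,2,3,3a,4,5,8,8a-octahydroazulen-4-yl 3,4-dimethoxybenzoate F10. Still–Gennari olefination (KN(SiMe3)2, 18-crown-6, acetaldehyde, THF, −78 °C) then forms the (Z)-2-methylbut-2-enoate and arrives at 30.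

## Further compounds

F1 | step 11 | (1Z,3R)-1-[(tert-butyldimethylsilyl)oxy]-6-methyl-1-[(1S,2S)-2-methylcyclopropyl]-3-(propan-2-yl)octa-1,6,7-trien-3-ol | C=C=C(C)CC[C@@](O)(C(C)C)/C=C(\O[Si](C)(C)C(C)(C)C)[C@H]1C[C@@H]1C
F2 | step 11 | (1R,3aS,6S,8aS)-8-[(tert-butyldimethylsilyl)oxy]-3a,6-dimethyl-4-methylidene-1-(propan-2-yl)-1,2,3,3a,4,5,6,8a-octahydroazulen-1-ol | C=C1C[C@H](C)C=C(O[Si](C)(C)C(C)(C)C)[C@H]2[C@]1(C)CC[C@@]2(O)C(C)C
F3 | step 18 | (3R,3aS,4S,8S,8aS)-3,8-dihydroxy-6,8a-dimethyl-3-(propan-2-yl)-1,2,3,3a,4,5,8,8a-octahydroazulen-4-yl 3,4-dimethoxybenzoate | O[C@H]1C=C(C)C[C@H](OC(=O)c3ccc(OC)c(OC)c3)[C@@H]2[C@]1(C)CC[C@@]2(O)C(C)C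
F4 | step 18 | (3R,3aS,4S,8R,8aS)-3-hydroxy-6,8a-dimethyl-8-[(4-nitrobenzoyl)oxy]-3-(propan-2-yl)-1,2,3,3a,4,5,8,8a-octahydroazulen-4-yl 3,4-dimethoxybenzoate | O=C(O[C@@H]1C=C(C)C[C@H](OC(=O)c3ccc(OC)c(OC)c3)[C@@H]2[C@]1(C)CC[C@@]2(O)C(C)C)c1ccc(cc1)[N+](=O)[O-]
F5 | step 13 | (3R,3aS,6S,8aS)-6,8a-dimethyl-8-methylidene-3-(propan-2-yl)-3-[(triethylsilyl)oxy]octahydroazulen-4(1H)-one | C=C1C[C@H](C)CC(=O)[C@H]2[C@]1(C)CC[C@@]2(O[Si](CC)(CC)CC)C(C)C
F6 | step 13 | (3R,3aR,6S,8aS)-6,8a-dimethyl-8-methylidene-3-(propan-2-yl)-3-[(triethylsilyl)oxy]octahydroazulen-4(1H)-one | C=C1C[C@H](C)CC(=O)[C@@H]2[C@]1(C)CC[C@@]2(O[Si](CC)(CC)CC)C(C)C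
F7 | step 5 | 4-methyl-1-[(1S,2S)-2-methylcyclopropyl]pent-2-yn-1-one | CC(C)C#CC(=O)[C@H]1C[C@@H]1C
F8 | step 5 | (2Z)-3-iodo-4-methyl-1-[(1S,2S)-2-methylcyclopropyl]pent-2-en-1-one | CC(C)/C(I)=C/C(=O)[C@H]1C[C@@H]1C
F9 | step 5 | (3-methylpenta-3,4-dien-1-yl)zinc bromide | C=C=C(C)CC[Zn]Br
F10 | step 19 | (3R,3aS,4S,8R,8aS)-8-({2-[bis(2,2,2-trifluoroethoxy)phosphoryl]propanoyl}oxy)-3-hydroxy-6,8a-dimethyl-3-(propan-2-yl)-1,2,3,3a,4,5,8,8a-octahydroazulen-4-yl 3,4-dimethoxybenzoate | CC(C(=O)O[C@@H]1C=C(C)C[C@H](OC(=O)c3ccc(OC)c(OC)c3)[C@@H]2[C@]1(C)CC[C@@]2(O)C(C)C)P(=O)(OCC(F)(F)F)OCC(F)(F)F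
A1 | alternative 1 | bicyclic cycloheptadienol with C1 hydroxyl, C2=C3 and C5=C6 olefins, C10 methyl and the C7 ketone as ethylene ketal | O[C@@H]1C=C(C)CC=C2[C@]1(C)CCC23OCCO3
A2 | alternative 2 | methyl 2-[(tert-butyldimethylsilyloxy)methyl]-2-methyl-5-oxocyclopentane-1-carboxylate | COC(=O)[C@H]1C(=O)CC[C@]1(C)CO[Si](C)(C)C(C)(C)C
A3 | alternative 3 | ring A enone with C1 ketone, C2=C3 olefin, C5 veratrate and C7 trimethylsilyl ether | O=C1C=C(C)C[C@H](OC(=O)c2ccc(OC)c(OC)c2)[C@@H]2[C@]1(C)CC[C@@]2(O[Si](C)(C)C)C(C)C
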